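**Retrosynthetic overview**

1. The strategy rests on the central bicyclo[3.2.1]octene. The quaternary carbon common to all four rings and the C(CH3)(CO2CH3) carbon sit on either side of the CH of its two-carbon bridge, with methyl syn to the cyclopentane CH2 as in an E-2-methyl-enoate. Its three-carbon bridge CH=CH–C(=CH–O) is the enol-ether bridge of a norbornene with one carbon inserted.
2. Target ⇒ lactol + isovaleryl chloride; dihydropyran ⇒ 1,5-dialdehyde equivalent from a bicyclo[3.2.1]octenone (spiro-epoxide homologation of the ketone, cleavage of a vinyl group).
3. Bicyclo[3.2.1]octenone ⇒ norbornene silyl enol ether (cyclopropanation, oxidative one-carbon ring expansion) ⇒ intramolecular Diels–Alder reaction of a 1-alkyl-2-silyloxycyclopentadiene carrying an E-tiglate.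
4. Diene precursor ⇒ cyclopentenone silyl dienol ether + linear allylic carbonate (iridium-catalysed branched allylic alkylation, the only catalyst-controlled stereocentre); carbonate ⇒ pent-4-enal by Wittig olefination and cross metathesis.
5. Ring order: the bought cyclopentenone ring becomes the diene; the cyclopentane and the norbornene six-membered ring close together; ring expansion gives the bicyclo[3.2.1]octenone; the dihydropyran closes last.

Key step: step 6

Assumption: the absolute sense of the iridium-catalysed alkylation is taken from the accepted facial model of this catalyst family; the ligand antipode that gives the (R)-configured allylic carbon is the one used, and nothing else in the route depends on this choice.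

Locants for the tricycles: tricyclo[5.2.1.0(1,5)]decane in 11–12 and tricyclo[5.3.1.0(1,5)]undecane in 13–19. C1 is the quaternary bridgehead, C2 the carbon bearing the vinyl (later formyl) group, C5 the ring-fusion CH, C6 the C(CH3)(CO2CH3) carbon, C7 the bridgehead CH, and the highest locant is the one-carbon bridge.

**Step 1**
Reactants: 1 pent-4-enal; 2 methyl 2-(triphenylphosphoranylidene)propanoate
Product: 3 methyl (2E)-2-methylhepta-2,6-dienoate
Conditions: CH2Cl2, rt
Reagents that add atoms: none
Why: Wittig olefination with a stabilised ylide is E-selective, which places the methyl group cis to the chain as the later cycloaddition requires.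

**Step 2**
Reactants: 3 methyl (2E)-2-methylhepta-2,6-dienoate; 4 allyl methyl carbonate
Product: 5 methyl (2E,6E)-8-[(methoxycarbonyl)oxy]-2-methylocta-2,6-dienoate
Conditions: 4 (3 equiv), second-generation Hoveyda–Grubbs catalyst RuCl2(H2IMes)(=CH-C6H4-2-OiPr) (3 mol%), CH2Cl2, 40 °C; E isomer purified
Reagents that add atoms: none
Why: Olefin cross metathesis engages only the monosubstituted alkene because the trisubstituted conjugated tiglate alkene does not load the ruthenium carbene, and the E allylic carbonate is the thermodynamically preferred product.

**Step 3**
Reactants: 6 cyclopent-2-en-1-one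
Product: 8 2-(trimethylsilyloxy)cyclopenta-1,3-diene, via lithium dienolate 7 (not isolated)
Conditions: LiN(iPr)2, THF, −78 °C; Me3SiCl, −78 → 0 °C; non-aqueous work-up, kept cold and used at once
Reagents that add atoms: chlorotrimethylsilane, C[Si](C)(C)Cl
Why: Kinetic deprotonation at the saturated alpha-prime carbon gives the cross-conjugated dienolate, and O-silylation (silyl enol ether formation) traps it before proton transfer can equilibrate it.

**Step 4**
Reactants: 5 methyl (2E,6E)-8-[(methoxycarbonyl)oxy]-2-methylocta-2,6-dienoate; 8 2-(trimethylsilyloxy)cyclopenta-1,3-diene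
Product: 9 methyl (2E,6R)-2-methyl-6-(2-oxocyclopent-3-en-1-yl)octa-2,7-dienoate (both epimers at the ring carbon)
Conditions: [Ir(cod)Cl]2 (2 mol%), binaphthol-derived N,N-bis(1-phenylethyl)phosphoramidite (4 mol%, preactivated with n-PrNH2), KF, 18-crown-6, THF, rt
Reagents that add atoms: none
Why: Iridium-catalysed asymmetric allylic alkylation, in which fluoride releases the cross-conjugated dienolate and this attacks the substituted terminus of the allyliridium intermediate on the face away from the metal, so that the catalyst sets the allylic (R) centre while the adjacent ring carbon forms unselectively and is erased in step 5.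

**Step 5**
Reactants: 9 methyl (2E,6R)-2-methyl-6-(2-oxocyclopent-3-en-1-yl)octa-2,7-dienoate
Product: 10 methyl (2E,6R)-6-[2-(tert-butyldimethylsilyloxy)cyclopenta-1,3-dien-1-yl]-2-methylocta-2,7-dienoate
Conditions: TBSOTf, Et3N, CH2Cl2, −78 → 0 °C; rapid filtration through Et3N-deactivated silica
Reagents that add atoms: tert-butyldimethylsilyl trifluoromethanesulfonate, CC(C)(C)[Si](C)(C)OS(=O)(=O)C(F)(F)F
Why: Soft enolisation (O-silylation, then deprotonation by the amine) turns both ring epimers into the same 2-silyloxycyclopentadiene, whose double-bond isomers interconvert by 1,5-hydrogen shifts, so it does not matter which of them forms first.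

**Step 6**
Reactants: 10 methyl (2E,6R)-6-[2-(tert-butyldimethylsilyloxy)cyclopenta-1,3-dien-1-yl]-2-methylocta-2,7-dienoate
Product: 11 methyl 9-(tert-butyldimethylsilyloxy)-6-methyl-2-vinyltricyclo[5.2.1.0(1,5)]dec-8-ene-6-carboxylate (ester endo; methyl and C4 exo; vinyl on C2 syn to C10)
Conditions: PhMe (0.01 M), BHT (cat.), 140 °C, sealed tube; diastereomers separated at this stage
Reagents that add atoms: none
Why: The silyl dienol ether tautomers exchange by 1,5-hydrogen shifts and only the one with the tether on a diene terminus can reach the enoate, so it is consumed in a concerted, normal-electron-demand intramolecular Diels–Alder reaction, the closest known type being the cyclisation of 1-(alkenyl-tethered) cyclopentadienes to tricyclo[5.2.1.0(1,5)]decenes. Two bonds form, tethered diene terminus to the enoate beta carbon and far diene terminus to the alpha carbon; the cyclopentane closes as the fused ring of a type 1 cycloaddition over the three-atom tether, which can only span the exo side, and the six-membered norbornene ring is the cycloaddition ring itself. The 2-silyloxy group raises the HOMO and puts its largest coefficient on the tethered terminus, which matches the beta carbon of the tiglate, so tether and electronics point the same way. The four new stereocentres (two quaternary carbons, the bridgehead CH and the ring-fusion CH) take their relative configuration from the exo tether and the E-alkene, which put methyl exo and the ester endo, and their absolute configuration from the allylic (R) centre. The selectivity that has to be earned is the diene face: A(1,3) strain with the silyloxy group holds the allylic hydrogen in the diene plane next to oxygen, so the tether lies on one face and the vinyl group on the other, and the dienophile arrives on the tether face. The relay centre therefore ends with vinyl syn to the one-carbon bridge, which is epimeric to the target and is corrected in step 13.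

**Step 7**
Reactants: 11 methyl 9-(tert-butyldimethylsilyloxy)-6-methyl-2-vinyltricyclo[5.2.1.0(1,5)]dec-8-ene-6-carboxylate
Product: 12 exo-siloxycyclopropane (CH2 added across C8–C9 of 11 on the face of C10)
Conditions: Et2Zn, CH2I2, CH2Cl2, 0 °C → rt
Reagents that add atoms: diiodomethane, ICI
Why: Simmons–Smith cyclopropanation with the zinc carbenoid picks the strained electron-rich silyl enol ether over the terminal vinyl group and adds from the exo face because the endo face is covered by the ester, which fixes both new cyclopropane stereocentres.

**Step 8**
Reactants: 12 exo-siloxycyclopropane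
Product: 14 methyl 6-methyl-10-oxo-2-vinyltricyclo[5.3.1.0(1,5)]undec-8-ene-6-carboxylate, via beta-chloroketone 13 (not isolated)
Conditions: FeCl3, DMF, 0 °C → rt; then NaOAc, MeOH, reflux
Reagents that add atoms: none
Why: FeCl3 ring expansion of a siloxycyclopropane (Ito–Saegusa type), in which one-electron oxidation gives an oxy radical that cleaves the cyclopropane bond shared with the six-membered ring, the resulting secondary radical takes chlorine, and acetate then eliminates HCl through the only enolisable position to give the bicyclo[3.2.1]octenone.

**Step 9**
Reactants: 14 methyl 6-methyl-10-oxo-2-vinyltricyclo[5.3.1.0(1,5)]undec-8-ene-6-carboxylate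
Product: 15 methyl 2-formyl-6-methyl-10-oxotricyclo[5.3.1.0(1,5)]undec-8-ene-6-carboxylate
Conditions: O3, CH2Cl2, −78 °C (Sudan Red 7B as end-point indicator); PPh3, −78 °C → rt
Reagents that add atoms: ozone, [O-][O+]=O
Why: Ozonolysis with reductive work-up cleaves the isolated monosubstituted alkene well before the electron-poor enone alkene, the indicator stopping the gas at that point, and the configuration next to the new aldehyde is of no consequence because it is reset in step 13.

**Step 10**
Reactants: 15 methyl 2-formyl-6-methyl-10-oxotricyclo[5.3.1.0(1,5)]undec-8-ene-6-carboxylate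
Product: 16 methyl 2-(dimethoxymethyl)-6-methyl-10-oxotricyclo[5.3.1.0(1,5)]undec-8-ene-6-carboxylate
Conditions: HC(OMe)3, PPTS (cat.), MeOH, rt
Reagents that add atoms: trimethyl orthoformate, COC(OC)OC; methanol, CO
Why: Acetalisation is selective for the aldehyde because the conjugated ketone next to a quaternary carbon is far less electrophilic.

**Step 11**
Reactants: 16 methyl 2-(dimethoxymethyl)-6-methyl-10-oxotricyclo[5.3.1.0(1,5)]undec-8-ene-6-carboxylate
Product: 17 vinyl spiro-epoxide at C10 (either epoxide epimer)
Conditions: Me3S+ I−, n-BuLi, THF, −10 °C → rt
Reagents that add atoms: trimethylsulfonium iodide, C[S+](C)C.[I-]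
Why: Corey–Chaykovsky epoxidation, in which the unstabilised sulfonium ylide adds irreversibly to the carbonyl carbon of the non-enolisable enone (1,2 and not 1,4) and closes the epoxide, whose configuration is irrelevant because that carbon becomes trigonal again.

**Step 12**
Reactants: 17 vinyl spiro-epoxide
Product: 18 methyl 2-(dimethoxymethyl)-10-formyl-6-methyltricyclo[5.3.1.0(1,5)]undec-8-ene-6-carboxylate (C10 epimers)
Conditions: BF3·OEt2 (0.2 equiv), CH2Cl2, −78 °C; Et3N quench
Reagents that add atoms: none
Why: Meinwald rearrangement, in which the epoxide ionises at its tertiary allylic carbon and a 1,2-hydride shift from the CH2 (the only group that can migrate) gives the aldehyde, while any ionisation of the acetal can only lead to the cyclic methyl acetal that step 13 hydrolyses to the same lactol.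

**Step 13**
Reactants: 18 methyl 2-(dimethoxymethyl)-10-formyl-6-methyltricyclo[5.3.1.0(1,5)]undec-8-ene-6-carboxylate
Product: 20 tetracyclic dienol-ether lactol, via dialdehyde 19 (not isolated)
Conditions: p-TsOH·H2O (0.2 equiv), THF–H2O (5:1), rt → 40 °C; used at once
Reagents that add atoms: water, O
Why: Acid hydrolysis frees the second aldehyde, the carbon next to it epimerises through its enol, and the dienol tautomer of the ring aldehyde adds through oxygen to that aldehyde (the ring-chain closure that turns iridoid-type 1,5-dialdehydes into enol lactols), which is open only to the epimer whose formyl carbon lies anti to the one-carbon bridge because only this cis-fused arrangement lets the new six-membered ring adopt a half-chair, so the relay centre is set under thermodynamic control by the rigid core.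

**Step 14**
Reactants: 20 tetracyclic dienol-ether lactol; 21 isovaleryl chloride
Product: 22 CNP0315847.1
Conditions: Et3N, DMAP (cat.), CH2Cl2, −20 → 0 °C
Reagents that add atoms: none
Why: DMAP-catalysed O-acylation of the lactol, whose anomers interconvert, should favour the less hindered pseudo-equatorial hydroxyl and so give the acyloxy group trans to the adjacent cyclopentane C–C bond as in the target, the pseudo-axial site being crowded by the endo hydrogen of the ring-fusion CH on the two-carbon bridge.

**Compound list**

1 | pent-4-enal | C=CCCC=O | starting material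
2 | methyl 2-(triphenylphosphoranylidene)propanoate | COC(=O)C(C)=P(c1ccccc1)(c1ccccc1)c1ccccc1 | starting material
3 | methyl (2E)-2-methylhepta-2,6-dienoate | C=CCC/C=C(\C)C(=O)OC | intermediate
4 | allyl methyl carbonate | C=CCOC(=O)OC | starting material
5 | methyl (2E,6E)-8-[(methoxycarbonyl)oxy]-2-methylocta-2,6-dienoate | COC(=O)OC/C=C/CC/C=C(\C)C(=O)OC | intermediate
6 | cyclopent-2-en-1-one | O=C1C=CCC1 | starting material
7 | lithium cyclopenta-1,4-dien-1-olate (cross-conjugated dienolate) | [Li+].[O-]C1=CCC=C1 | intermediate
8 | 2-(trimethylsilyloxy)cyclopenta-1,3-diene | C[Si](C)(C)OC1=CCC=C1 | intermediate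
9 | methyl (2E,6R)-2-methyl-6-(2-oxocyclopent-3-en-1-yl)octa-2,7-dienoate, both epimers at the ring carbon | O=C1C=CCC1[C@@H](C=C)CC/C=C(\C)C(=O)OC | intermediate
10 | methyl (2E,6R)-6-[2-(tert-butyldimethylsilyloxy)cyclopenta-1,3-dien-1-yl]-2-methylocta-2,7-dienoate (reactive tautomer) | CC(C)(C)[Si](C)(C)OC1=C(CC=C1)[C@@H](C=C)CC/C=C(\C)C(=O)OC | intermediate
11 | methyl 9-(tert-butyldimethylsilyloxy)-6-methyl-2-vinyltricyclo[5.2.1.0(1,5)]dec-8-ene-6-carboxylate; ester endo, methyl and C4 exo, vinyl on C2 syn to C10 | COC(=O)[C@]1(C)[C@@H]2C=C(O[Si](C)(C)C(C)(C)C)[C@]3(C2)[C@@H](C=C)CC[C@@H]13 | intermediate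
12 | exo-siloxycyclopropane: 11 with CH2 bridging C8 and C9 on the face of C10 | COC(=O)[C@]1(C)[C@@H]2[C@H]3C[C@@]3(O[Si](C)(C)C(C)(C)C)[C@]4(C2)[C@@H](C=C)CC[C@@H]14 | intermediate
13 | methyl 8-chloro-6-methyl-10-oxo-2-vinyltricyclo[5.3.1.0(1,5)]undecane-6-carboxylate (C8 epimers) | COC(=O)[C@]1(C)[C@@H]2C(Cl)CC(=O)[C@]3(C2)[C@@H](C=C)CC[C@@H]13 | intermediate
14 | methyl 6-methyl-10-oxo-2-vinyltricyclo[5.3.1.0(1,5)]undec-8-ene-6-carboxylate | COC(=O)[C@]1(C)[C@@H]2C=CC(=O)[C@]3(C2)[C@@H](C=C)CC[C@@H]13 | intermediate
15 | methyl 2-formyl-6-methyl-10-oxotricyclo[5.3.1.0(1,5)]undec-8-ene-6-carboxylate | COC(=O)[C@]1(C)[C@@H]2C=CC(=O)[C@]3(C2)[C@@H](C=O)CC[C@@H]13 | intermediate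
16 | methyl 2-(dimethoxymethyl)-6-methyl-10-oxotricyclo[5.3.1.0(1,5)]undec-8-ene-6-carboxylate | COC(=O)[C@]1(C)[C@@H]2C=CC(=O)[C@]3(C2)[C@@H](C(OC)OC)CC[C@@H]13 | intermediate
17 | vinyl spiro-epoxide: 16 with the C10 carbonyl replaced by a spiro-oxirane (either epimer) | COC(=O)[C@]1(C)[C@@H]2C=CC3(CO3)[C@]4(C2)[C@@H](C(OC)OC)CC[C@@H]14 | intermediate
18 | methyl 2-(dimethoxymethyl)-10-formyl-6-methyltricyclo[5.3.1.0(1,5)]undec-8-ene-6-carboxylate (C10 epimers) | COC(=O)[C@]1(C)[C@@H]2C=CC(C=O)[C@]3(C2)[C@@H](C(OC)OC)CC[C@@H]13 | intermediate
19 | methyl 2,10-diformyl-6-methyltricyclo[5.3.1.0(1,5)]undec-8-ene-6-carboxylate (equilibrating at C2 and C10) | COC(=O)[C@]1(C)[C@@H]2C=CC(C=O)[C@]3(C2)C(C=O)CC[C@@H]13 | intermediate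
20 | tetracyclic dienol-ether lactol (enol hemiacetal between the two formyl carbons of 19; C2 inverted, OH pseudo-equatorial) | COC(=O)[C@]1(C)[C@@H]2C=CC3=CO[C@@H](O)[C@@H]4CC[C@@H]1[C@]34C2 | intermediate
21 | isovaleryl chloride (3-methylbutanoyl chloride) | CC(C)CC(=O)Cl | starting material
22 | CNP0315847.1, the 3-methylbutanoate of lactol 20 | COC(=O)[C@]1(C)[C@@H]2C=CC3=CO[C@@H](OC(=O)CC(C)C)[C@@H]4CC[C@@H]1[C@]34C2 | target

**Step count**

Total: 14 steps. Longest linear sequence: 13 steps (steps 1, 2 and 4–14, from pent-4-enal); step 3 is a one-step side branch from cyclopent-2-en-1-one.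

**Three steps most likely to fail**

Step 6. The cycloaddition may stall, because a trisubstituted enoate has to build two quaternary carbons. The diene may also be lost to dimerisation, or its two faces may be attacked with poor discrimination. Because the relay centre is epimerised later, any facial leakage not removed at 11 would return as loss of enantiomeric purity. Fallback: set out from enone 9 and close both bonds ionically. LiN(SiMe3)2 in THF at −78 → 0 °C should trigger an intramolecular double Michael addition (alpha-prime enolate carbon to the beta carbon of the tiglate, then the ester enolate to the beta carbon of the enone). This gives the tricyclic ketone methyl 6-methyl-9-oxo-2-vinyltricyclo[5.2.1.0(1,5)]decane-6-carboxylate F1. TBSOTf and Et3N then silylate its only enolisable position and return the route to 11. In this variant the ester-bearing quaternary centre is set in the second Michael closure and not by the alkene geometry, so its configuration would have to be checked.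

Step 4. Diene 8 may isomerise by 1,5-hydrogen shift or dimerise before it is alkylated, and the released dienolate may give linear or otherwise misplaced alkylation. Fallback: set out from carbonate 5 and run the same iridium-catalysed alkylation with stable, commercial 1-(trimethylsilyloxy)cyclopentene. This gives methyl (2E,6R)-2-methyl-6-(2-oxocyclopentyl)octa-2,7-dienoate F2. Kinetic enolisation on the CH2 side (LiN(iPr)2, Me3SiCl, THF, −78 °C) gives methyl (2E,6R)-2-methyl-6-[2-(trimethylsilyloxy)cyclopent-2-en-1-yl]octa-2,7-dienoate F3. Saegusa–Ito dehydrogenation with Pd(OAc)2 in MeCN returns the route to enone 9.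

Step 13. The hydrolytic cascade may leak into the conjugated enal by protonation of the dienol at its far carbon, leaving an open dialdehyde that does not close. Epimerisation next to the second aldehyde may also be incomplete. Fallback: set out from 18 and close the ring without water. Camphorsulfonic acid with 4 Å sieves in benzene at 60 °C should ionise the dimethyl acetal, equilibrate the adjacent carbon through the methyl enol ether, and let the dienol oxygen capture the oxocarbenium ion. Loss of methanol makes this closure irreversible, and it gives the cyclic methyl acetal (1-O-methyl ether of the lactol) F4. Brief treatment with PPTS in wet THF at 0 °C exchanges OMe for OH under kinetic control and returns the route to lactol 20.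

**Further compounds**

F1 | step 6 | methyl 6-methyl-9-oxo-2-vinyltricyclo[5.2.1.0(1,5)]decane-6-carboxylate | COC(=O)[C@]1(C)[C@@H]2CC(=O)[C@]3(C2)[C@@H](C=C)CC[C@@H]13
F2 | step 4 | methyl (2E,6R)-2-methyl-6-(2-oxocyclopentyl)octa-2,7-dienoate (both ring epimers) | O=C1CCCC1[C@@H](C=C)CC/C=C(\C)C(=O)OC
F3 | step 4 | methyl (2E,6R)-2-methyl-6-[2-(trimethylsilyloxy)cyclopent-2-en-1-yl]octa-2,7-dienoate | C[Si](C)(C)OC1=CCCC1[C@@H](C=C)CC/C=C(\C)C(=O)OC
F4 | step 13 | cyclic methyl acetal of lactol 20 (anomeric mixture) | COC(=O)[C@]1(C)[C@@H]2C=CC3=COC(OC)[C@@H]4CC[C@@H]1[C@]34C2
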